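If starting material and single product take up the same reagent, each at a rate proportional to both partners, the reagent cancels from the ratio of the two rates. Integrated, that ratio puts single product on one curve against a, the fraction of starting material left: single = (a^s − a)/(1 − s), where s is the selectivity factor, the rate constant of single product with reagent over that of starting material with reagent.

in all of them: starting material 0.18 M
- midnight: reagent 0.27 M; run made earlier
- dusk: reagent 0.33 M; run made earlier
- summer: reagent 0.36 M; run made earlier
- ash: reagent 0.220 M; time 2.5 h
- cedar: reagent 0.430 M; time 2.5 h

| run | time / h | side product / % | starting material / % | tris adduct / % | double product / % | single product / % |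
|---|---|---|---|---|---|---|
| midnight | 0.200 | 0 | 44.9 | 0.8 | 6.2 | 46.6 |
| midnight | 0.667 | 5.8 | 17.8 | 4.3 | 13.8 | 57.0 |
| midnight | 1.33 | 14.8 | 10.5 | 8.8 | 11.1 | 53.1 |
| midnight | 2.00 | 23.6 | 7.3 | 9.6 | 6.8 | 50.8 |
| midnight | 2.50 | 26.9 | 7.0 | 11.1 | 5.2 | 50.2 |
| dusk | 0.200 | 0.4 | 37.1 | 1.6 | 9.3 | 51.1 |
| dusk | 0.667 | 8.6 | 10.8 | 9.4 | 16.5 | 55.2 |
| dusk | 1.33 | 21.4 | 5.6 | 14.6 | 11.9 | 45.7 |
| dusk | 2.00 | 32.4 | 3.0 | 16.5 | 7.8 | 40.5 |
| dusk | 2.50 | 35.7 | 1.8 | 16.5 | 4.0 | 38.7 |
| summer | 0.200 | 1.3 | 34.8 | 1.2 | 10.3 | 53.2 |
| summer | 0.667 | 9.6 | 9.4 | 9.9 | 17.1 | 52.9 |
| summer | 1.33 | 24.2 | 2.9 | 17.6 | 12.9 | 42.8 |
| summer | 2.00 | 34.6 | 2.0 | 20.2 | 6.6 | 35.5 |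
| summer | 2.50 | 40.7 | 0.5 | 20.6 | 6.1 | 32.5 |

(readings scatter by 0.5 percentage points)

- candidate steps: double product + by-product -> side product; reagent + double product -> tris adduct + by-product; reagent + single product -> double product + by-product; starting material + reagent -> single product + by-product

- which of these there is most of at the end, counted by the starting material in it, ash (tris adduct / side product / double product / starting material / single product)
- which of these there is most of at the end, counted by the starting material in it, cedar (tris adduct / side product / double product / starting material / single product)
- amount of the one of these that there is most of at the end, in percent of the starting material charged, ash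
- amount of the one of these that there is most of at the end, in percent of the starting material charged, cedar

Between two readings, the starting material lost minus the single product gained is what passed on to double product, and by the same ratio of rates that amount is about s times the mean single product times the natural logarithm of the fall in a. Midnight's readings at 0.200 h and 0.667 h give in this way a selectivity factor of 0.348, a value read from readings and carrying their scatter. The curve then has its ceiling at 56.9 % single product.

Counting 1 reagent per single product and 2 per double or side product, with tris adduct set aside, reaching that ceiling costs 1.03 equivalents. Ash carries 1.22, slightly more than that. Midnight had spent 1.48 of its 1.50 equivalents by 2.50 h, so ash should use its charge too and end just under the ceiling, with single product first.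

Summer already holds more side product, 40.7 %, than single product, 32.5 %. Cedar, with still more reagent, should therefore end with side product first, somewhat above that reading.

The forecast gives single product at 57 % (53 % to 61 %) for ash, close to the ceiling reckoned here, and side product at 47 % (43 % to 52 %) for cedar, holding that “the outcome is mainly set by reagent equivalents”.

The flasks give single product at 56.2 % in ash and side product at 44.5 % in cedar.

    double product + by-product → side product (k = 0.00164 L mol⁻¹ s⁻¹)
    reagent + double product → tris adduct + by-product (k = 0.00236 L mol⁻¹ s⁻¹)
    reagent + single product → double product + by-product (k = 0.00187 L mol⁻¹ s⁻¹)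
    starting material + reagent → single product + by-product (k = 0.00539 L mol⁻¹ s⁻¹)

In ash, single product is made 4.29 times faster than it is used up at 0.167 h, while its half-life by the reagent step alone, at the charged concentrations, is 0.47 h, short against the 2.5 h of the run; at the end, 1.6 % of the reagent charge remains. With 15 % of the starting material left in ash, the curve at 0.348 gives 56.2 % single product, and in the neighbour flask with 0.31 M of starting material, which keeps 40 % of it, the curve gives 50.1 % against the 50.2 % that flask holds.

All runs were computed on assumed constants; scatter was added.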